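## Structural features

The target has a single ring, a γ-butyrolactone (O1, C2 carbonyl, C3, C4, C5) that carries an E exocyclic alkylidene at C3, an acetoxy group at C4 (S) and a 2-methylprop-1-enyl group at C5 (R), the last two trans to each other. The alkylidene carbon C1′ begins a ten-carbon chain (C1′ to C10′) with a free allylic carbinol at C3′ (R), an E trisubstituted alkene C4′=C5′, a Z trisubstituted alkene C8′=C9′ and an allylic ether from C10′ to an (E)-4-hydroxycinnamyl unit. C4 and C5 are contiguous stereocentres, whereas C3′ is separated from C4 by the C3=C1′ double bond and the C2′ methylene, a 1,5-relationship that the ring cannot relay. Several groups are fragile: the C4 acetate is allylic and β to the lactone carbonyl, so that base can cause elimination or acyl transfer, the alkylidene lactone is a Michael acceptor, the 4-oxygenated cinnamyl ether ionises easily under acid, and the Z alkene and the free phenol narrow the choice of reagents further. The real difficulties are the remote C3′ centre, the geometry of the C3=C1′ alkene and the differentiation of two secondary allylic oxygens, of which C4 is acylated and C3′ is free. The key step uses the fact that C2′ is the γ-carbon of the C2(=O)–C3=C1′ enoate, a vinylogous enolate position, while C3′ is a carbinol carbon that can come from an aldehyde. The full descriptor set is (3E,4S,5R,3′R,4′E,8′Z) with an E cinnamyl alkene, and the trans C4–O/C5–C arrangement with both descriptors matches 2-deoxy-D-ribono-1,4-lactone, so both ring centres can be carried over without inversion.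

## Logic of the disconnections

**23 ⇒ 19.** The acetyl C–O bond at C4 is cut, and the free O–H groups at C3′ and on the arene are traded for O–Si bonds, passing through 22, 21 and 20. The aldol delivers C3′ as the free hydroxyl and C4 as a silyl ether, the reverse of the target, so an exchange is unavoidable. The gain is that all skeletal work ends at 19. The demand is a C4 silyl group that leaves while two bulkier silyl ethers stay, and a last deprotection that is not basic.

**19 ⇒ 10 + 18.** The C2′–C3′ bond is cut. This is the only place where a bond can be made at a vinylogous enolate carbon and a carbinol carbon at once, and it splits the molecule into two halves of similar size. The gain is full convergence, with C3′ set by a catalyst and not by the distant ring. The demand is γ-selective attack, one aldehyde face, an E alkene on return of the enoate, and a Lewis acid mild enough for the silyl ethers and the cinnamyl ether.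

**10 ⇒ 9 ⇒ 7 ⇒ 5 + 6.** The C3–C1′ bond is cut by an aldol addition followed by dehydration through 8, and the dienolate is traced to γ-deprotonation of 9. The two carbons of 6 become C1′ and C2′. The gain is a simple 4,5-disubstituted lactone. The demand is that the lactone enolate and the dienolate are trapped before they expel the C4 silyloxy group.

**5 ⇒ 4 ⇒ 3 ⇒ 2 ⇒ 1.** The C1″=C2″ alkene of the isobutenyl group is cut by a carbonyl olefination, and the aldehyde is traced through oxidation and silylation to the lactone of the sugar. Both ring stereocentres are then bought, not made. The demand is that the α,β-dioxygenated aldehyde 4 is not enolised during olefination.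

**18 ⇒ 16.** No skeletal bond is cut; the C3′ aldehyde is traced to the (E)-methyl group of a gem-dimethyl alkene by allylic C–H oxidation through 17. The gain is that the whole carbon chain comes from 15. The demand is site selectivity for the terminal alkene over the two other alkenes and the ether methylenes.

**16 ⇒ 14 + 15; 14 ⇒ 13 ⇒ 12 ⇒ 11.** The ether O–CH2 bond on the cinnamyl side is cut, and the bromide is traced by functional-group changes to the phenolic ester. The cut is on the cinnamyl side so that the Z-allylic alcohol is used unchanged as the nucleophile. The demand is that the alkoxide displaces bromide faster than it attacks the aryl silyl ether.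

## Other disconnections considered

Alternative 1: The cut is the C5–C1″ bond of the early lactone. Under constant-current electrolysis with NiCl2·6H2O and 2,2′-bipyridine, the tartrate-derived N-hydroxyphthalimide ester A1 would lose CO2, and the C5 radical would couple with 1-bromo-2-methylprop-1-ene A2. The product would be the trans isobutenyl lactone A3, which is the same compound as 5.
- In its favour: it avoids the enolisable aldehyde 4 and the basic ylide of step 4, so the epimerisation and β-elimination risks of that step disappear. On this point it is better than the chosen plan. The configuration of the acid carbon of A1 is irrelevant because the radical is planar.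
- Against it: C5 would be created under 1,2-induction from a single silyloxy group. In the chosen plan C5 is inherited and no new ring centre is made, which is more certain.
- Structure: it solves only the first four steps; C3′, the exocyclic alkene and the union are untouched, so everything after A3 is equal.
- Mechanism: radical capture at nickel against polar olefination. The radical route is more tolerant, but it needs electrochemical equipment.
- Step economy: A1 needs carboxyl differentiation and a one-carbon homologation, so it is unlikely to be shorter than the four steps from 1 to 5. At best it is equal.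

Alternative 2: The cuts are C3–C2 and C2–O1. Zerovalent palladium, as Pd(PPh3)4, would insert into the C3–I bond of the acyclic alkenyl iodide diol A4 and take up carbon monoxide A5, and the C5 hydroxyl would capture the acylpalladium. The product would be the 4-hydroxy alkylidene lactone A6, identical with 21.
- In its favour: the exocyclic geometry is fixed by the alkenyl iodide and transferred with retention. That is firmer than the conformational control in step 13, so it is better on this point. A6 enters the route two steps later than 19, so the endgame would be shorter, with acetylation and desilylation only. No lactone enolate or dienolate with a β-leaving group is needed.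
- Against it: A4 must already hold C3′, the C4/C5 diol and a stereodefined trisubstituted alkenyl iodide on an acyclic polyene. The hardest problem, C3′, is moved earlier and not solved.
- Structure: the route is linear with late ring formation. The chosen plan is more convergent and takes C4/C5 from the chiral pool.
- Mechanism: zerovalent palladium meets two allylic alcohols and two allylic ethers, so π-allyl side reactions are possible; five-ring closure should beat four-ring closure. A5 is a toxic gas, which makes the chosen plan safer.
- Step economy: probably worse overall, despite the shorter endgame.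

Alternative 3: The cut is O1–C5. Zerovalent palladium, formed from Pd2(dba)3 and PPh3, would ionise the tertiary allylic alcohol of the hydroxy acid A7, and the carboxylate would attack the secondary allyl terminus. The product would be the tris-silylated trans lactone A8, identical with 20.
- In its favour: the ring, C5 and the isobutenyl alkene form in one step, with no olefination of a sensitive aldehyde. This is better than steps 3 and 4 of the chosen plan. Reversible ionisation of the allylic lactone could funnel both C5 epimers to the trans isomer. The endgame after A8 is the same as after 20, so it is equal there.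
- Against it: C5 would rest on a thermodynamic or kinetic preference relative to C4. In the chosen plan it is inherited.
- Structure: A7 is a fully elaborated α-alkylidene β-silyloxy acid whose alkene geometry, C4 and C3′ must all be set beforehand on an open chain. The route is less convergent.
- Mechanism: the regiochemistry, five- against seven-membered ring, is favourable. The same catalyst can, however, re-ionise the allylic lactone and touch the cinnamyl ether.
- Step economy: not expected to be shorter than the chosen plan.

Key step: step 13

Remarks on the chemistry (assumptions):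
- 2-Deoxy-D-ribose (1) is written open-chain but reacts as its cyclic hemiacetal.
- Methyl (E)-4-hydroxycinnamate (11) is used as the commercial form of the coumaric acid unit.
- The (R,R)-bisphosphoramide is assumed to direct addition to the Re face of the aldehyde. The (S,S)-enantiomer is the direct replacement if the sense is the opposite, to be checked on 19 by MTPA ester analysis.

## Route

**Step 1**
Reactants: 1 2-deoxy-D-ribose
Product: 2 2-deoxy-D-ribono-1,4-lactone [(4S,5R)-4-hydroxy-5-(hydroxymethyl)oxolan-2-one]
Conditions: Br2, H2O, 20 °C, dark, 4–5 d; then Ag2CO3, filter, evaporate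
Reagents that add atoms: none
Why: Bromine-water oxidation of the cyclic hemiacetal of an aldose to the aldono-1,4-lactone; only the anomeric C–H is oxidised and both stereocentres (the future C4 and C5) are untouched.

**Step 2**
Reactants: 2 2-deoxy-D-ribono-1,4-lactone
Product: 3 (4S,5R)-4-(triethylsilyloxy)-5-[(triethylsilyloxy)methyl]oxolan-2-one
Conditions: Et3SiCl (2.4 equiv), imidazole, DMF, 0 °C → rt
Reagents that add atoms: chlorotriethylsilane, CC[Si](Cl)(CC)CC
Why: Imidazole-promoted silylation of a primary and a secondary alcohol; the triethylsilyl group is chosen because the primary ether can be oxidised directly in step 3 and the secondary one can later be removed beside tert-butyldimethylsilyl ethers.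

**Step 3**
Reactants: 3 bis(triethylsilyl) lactone
Product: 4 (2S,3S)-5-oxo-3-(triethylsilyloxy)oxolane-2-carbaldehyde
Conditions: (COCl)2, DMSO, CH2Cl2, −78 → −30 °C; Et3N, −78 → −20 °C; crude used directly
Reagents that add atoms: none
Why: Swern oxidation with in situ cleavage of the primary triethylsilyl ether: the chlorosulfonium reagent desilylates the unhindered primary ether far faster than the secondary one and the alkoxysulfonium is oxidised in the same flask. Keeping the amine stage cold limits epimerisation and β-elimination of the α,β-dioxygenated aldehyde; the change of descriptor at the ring carbon (R to S) is a priority effect only.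

**Step 4**
Reactants: 4 lactone aldehyde
Product: 5 (4S,5R)-5-(2-methylprop-1-en-1-yl)-4-(triethylsilyloxy)oxolan-2-one
Conditions: i-PrPPh3I, n-BuLi, THF, 0 °C; then 4, −78 → 0 °C
Reagents that add atoms: isopropyltriphenylphosphonium iodide, CC(C)[P+](c1ccccc1)(c1ccccc1)c1ccccc1.[I-]
Why: Wittig olefination with the non-stabilised isopropylidene ylide; at −78 °C the aldehyde reacts much faster than the lactone carbonyl and the symmetric ylide gives no alkene isomers. C5 takes no part in bond formation, so the trans relation to C4 is kept provided enolisation is avoided.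

**Step 5**
Reactants: 5 isobutenyl lactone; 6 acetaldehyde
Product: 7 (3S,4S,5R)-3-(1-hydroxyethyl)-5-(2-methylprop-1-en-1-yl)-4-(triethylsilyloxy)oxolan-2-one (both carbinol epimers)
Conditions: LiN(i-Pr)2, THF, −78 °C; MeCHO (3 equiv), −78 °C; AcOH quench at −78 °C
Reagents that add atoms: none
Why: Aldol addition of the lithium enolate of a γ-lactone to a simple aldehyde; at −78 °C the enolate of a β-silyloxy lactone adds faster than it expels silanolate, and the cold acidic quench prevents retro-aldol reaction and silyl migration. The electrophile should enter anti to the C4 silyl ether, but the new centres at C3 and C1′ are erased in steps 6 and 7.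

**Step 6**
Reactants: 7 aldol adduct
Product: 9 (3E,4S,5R)-3-ethylidene-5-(2-methylprop-1-en-1-yl)-4-(triethylsilyloxy)oxolan-2-one, via methanesulfonate of the aldol adduct 8 (not isolated)
Conditions: MsCl, Et3N, CH2Cl2, 0 °C; then DBU, 0 °C → rt
Reagents that add atoms: none
Why: Mesylation and base-induced E1cB elimination across C3–C1′ is the standard entry to α-alkylidene lactones; methanesulfonate is a far better leaving group than the C4 silanolate, which fixes the direction of elimination. The E isomer is expected to predominate, but the alkene geometry does not matter because step 7 turns either isomer into the same dienolate.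

**Step 7**
Reactants: 9 α-ethylidene lactone
Product: 10 tert-butyl{[(4S,5R)-3-ethenyl-5-(2-methylprop-1-en-1-yl)-4-(triethylsilyloxy)-4,5-dihydrofuran-2-yl]oxy}dimethylsilane
Conditions: LiN(i-Pr)2, THF–DMPU, −78 °C; t-BuMe2SiCl, −78 → −30 °C; pentane, cold aq. NaHCO3 wash; crude used directly
Reagents that add atoms: tert-butyl(chloro)dimethylsilane, CC(C)(C)[Si](C)(C)Cl
Why: Amide-base γ-deprotonation of the α,β-unsaturated lactone (the C2′ methyl is the only position whose anion is conjugated to the carbonyl) and O-silylation in the presence of DMPU give the silyl dienolate; the ring fixes the ketene acetal geometry, so 10 is a single isomer. Low temperature and prompt trapping limit loss of the C4 silanolate from the lithium dienolate.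

**Step 8**
Reactants: 11 methyl (E)-4-hydroxycinnamate
Product: 12 methyl (2E)-3-(4-{[tert-butyl(dimethyl)silyl]oxy}phenyl)prop-2-enoate
Conditions: t-BuMe2SiCl, imidazole, DMF, rt
Reagents that add atoms: tert-butyl(chloro)dimethylsilane, CC(C)(C)[Si](C)(C)Cl
Why: Silylation of a phenol with a silyl chloride and imidazole; the conjugated ester is inert.

**Step 9**
Reactants: 12 silylated cinnamate
Product: 13 (2E)-3-(4-{[tert-butyl(dimethyl)silyl]oxy}phenyl)prop-2-en-1-ol
Conditions: i-Bu2AlH (2.3 equiv), CH2Cl2, −78 °C; aq. potassium sodium tartrate
Reagents that add atoms: none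
Why: 1,2-Reduction of an α,β-unsaturated ester to the allylic alcohol with i-Bu2AlH at low temperature; the aryl silyl ether and the E alkene are not affected.

**Step 10**
Reactants: 13 silylated cinnamyl alcohol
Product: 14 {4-[(1E)-3-bromoprop-1-en-1-yl]phenoxy}(tert-butyl)dimethylsilane
Conditions: CBr4, PPh3, CH2Cl2, 0 °C; short silica plug, used at once
Reagents that add atoms: tetrabromomethane, BrC(Br)(Br)Br
Why: Appel bromination under nearly neutral conditions converts the primary allylic alcohol into the bromide by SN2 displacement of the oxyphosphonium group; the electron-rich cinnamyl bromide is used immediately to avoid ionisation.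

**Step 11**
Reactants: 14 silylated cinnamyl bromide; 15 nerol
Product: 16 tert-butyl(4-{(1E)-3-{[(2Z)-3,7-dimethylocta-2,6-dien-1-yl]oxy}prop-1-en-1-yl}phenoxy)dimethylsilane
Conditions: 15, NaH (1.0 equiv relative to 15), THF, 0 °C; alkoxide added slowly to 14, n-Bu4NI (cat.), THF, −20 → 0 °C
Reagents that add atoms: none
Why: Williamson ether synthesis by SN2 attack of the sodium alkoxide of 15 on the primary allylic bromide; inverse addition keeps the alkoxide concentration low so that displacement of bromide outruns attack at the aryl silyl ether. The Z alkene of 15 is not involved.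

**Step 12**
Reactants: 16 neryl cinnamyl ether
Product: 18 (2E,6Z)-8-{[(2E)-3-(4-{[tert-butyl(dimethyl)silyl]oxy}phenyl)prop-2-en-1-yl]oxy}-2,6-dimethylocta-2,6-dienal, via E allylic alcohol 17 (not isolated)
Conditions: SeO2 (0.4 equiv), t-BuOOH, salicylic acid (cat.), CH2Cl2, 0 °C → rt; crude mixture, MnO2, CH2Cl2, rt
Reagents that add atoms: selenium dioxide, O=[Se]=O; tert-butyl hydroperoxide, CC(C)(C)OO
Why: SeO2-catalysed allylic oxidation (ene reaction, then 2,3-sigmatropic shift) occurs at the most electron-rich trisubstituted alkene and, at a gem-dimethyl terminus, at the (E)-methyl group, giving the E allylic alcohol and some enal; MnO2 then oxidises only the allylic alcohol, so the mixture converges on the (2E)-enal. The C8′=C9′ alkene is deactivated by its allylic oxygen and the styrenyl alkene is less substituted.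

**Step 13**
Reactants: 10 silyl dienolate; 18 side-chain enal
Product: 19 (3E,4S,5R)-3-[(3R,4E,8Z)-10-{[(2E)-3-(4-{[tert-butyl(dimethyl)silyl]oxy}phenyl)prop-2-en-1-yl]oxy}-3-hydroxy-4,8-dimethyldeca-4,8-dien-1-ylidene]-5-(2-methylprop-1-en-1-yl)-4-(triethylsilyloxy)oxolan-2-one
Conditions: 18 (1.0 equiv), 10 (1.3 equiv), SiCl4 (1.2 equiv), (R,R)-bisphosphoramide 1,5-bis{methyl[(R)-N,N′-dimethyl-1,1′-binaphthyl-2,2′-diamino]phosphorylamino}pentane (5 mol%), i-Pr2NEt (0.2 equiv), CH2Cl2, −78 °C; cold aq. NaHCO3
Reagents that add atoms: none
Why: The bisphosphoramide binds SiCl4 and displaces chloride, giving a chiral cationic trichlorosilyl Lewis acid that activates only the aldehyde of 18; the γ-carbon C2′ of 10 adds through an open transition state, chloride removes the tert-butyldimethylsilyl group, and the C3=C1′ alkene and the lactone carbonyl are restored while the aldolate stays a trichlorosilyl ether until the hydrogen carbonate quench. The closest known reaction type is the Lewis-base-activated SiCl4 vinylogous Mukaiyama aldol of ester-derived silyl dienolates with conjugated aldehydes. No ring is closed; one C–C bond (C2′–C3′) and one stereocentre (C3′) are formed. C3′ is controlled by the catalyst: the (R,R)-enantiomer is expected to direct addition to the Re face of the aldehyde, which gives the (R)-carbinol, and the ring stereocentres lie five atoms away and should not interfere. γ-Selectivity is secured by the substrate, because the α-carbon C3 is fully substituted and flanked by the C4 silyl ether. The E geometry (C2′ cis to C4) follows from reaction through the s-trans C2=C3–C1′=C2′ conformer, in which the vinyl terminus avoids the bulky C2 silyloxy group. 1,2-Addition is ensured because the α-methyl enal is activated at oxygen and cannot enolise. Free SiCl4 is a weak Lewis acid and catalytic i-Pr2NEt scavenges HCl, so the silyl ethers and the cinnamyl ether should survive.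

**Step 14**
Reactants: 19 aldol product
Product: 20 3′-O-tert-butyldimethylsilyl ether of 19 [(3E,4S,5R)-lactone with C4 triethylsilyl ether, C3′ (R) and aryl tert-butyldimethylsilyl ethers]
Conditions: t-BuMe2SiOTf, 2,6-lutidine, CH2Cl2, −78 °C
Reagents that add atoms: tert-butyldimethylsilyl trifluoromethanesulfonate, CC(C)(C)[Si](C)(C)OS(=O)(=O)C(F)(F)F
Why: Silylation of the secondary allylic alcohol with a silyl triflate and a hindered pyridine base at −78 °C; no other nucleophilic site is present and C3′ is not epimerised.

**Step 15**
Reactants: 20 tris-silyl ether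
Product: 21 (3E,4S,5R)-4-hydroxy lactone with C3′ (R) and aryl tert-butyldimethylsilyl ethers
Conditions: pyridinium p-toluenesulfonate (0.2 equiv), MeOH–CH2Cl2, 0 °C
Reagents that add atoms: none
Why: Acid-catalysed methanolysis distinguishes silyl ethers by bulk: the secondary triethylsilyl ether is cleaved well before a secondary or an aryl tert-butyldimethylsilyl ether. The pyridinium salt at 0 °C is too weak an acid to ionise the cinnamyl ether.

**Step 16**
Reactants: 21 C4 alcohol
Product: 22 (3E,4S,5R)-4-acetoxy lactone with C3′ (R) and aryl tert-butyldimethylsilyl ethers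
Conditions: Ac2O, pyridine, DMAP (cat.), CH2Cl2, 0 °C → rt
Reagents that add atoms: acetic anhydride, CC(=O)OC(C)=O
Why: DMAP-catalysed acetylation of the only free hydroxyl; the amine bases are too weak to deprotonate C2′, so elimination of the new β-acetoxy group is not expected.

**Step 17**
Reactants: 22 acetate bis-silyl ether
Product: 23 target, (2R,3S,4E)-4-[(3R,4E,8Z)-3-hydroxy-10-{[(2E)-3-(4-hydroxyphenyl)prop-2-en-1-yl]oxy}-4,8-dimethyldeca-4,8-dien-1-ylidene]-2-(2-methylprop-1-en-1-yl)-5-oxooxolan-3-yl acetate
Conditions: HF·pyridine, pyridine, THF, 0 °C → rt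
Reagents that add atoms: none
Why: Fluoride-mediated cleavage of the remaining alkyl and aryl silyl ethers under buffered, mildly acidic conditions; this avoids the acetate elimination, acyl migration and conjugate addition that basic fluoride sources could cause.

## Compound list

1 | 2-deoxy-D-ribose | O=CC[C@H](O)[C@H](O)CO | starting material
2 | 2-deoxy-D-ribono-1,4-lactone, (4S,5R)-4-hydroxy-5-(hydroxymethyl)oxolan-2-one | O[C@H]1CC(=O)O[C@@H]1CO | intermediate
3 | (4S,5R)-4-(triethylsilyloxy)-5-[(triethylsilyloxy)methyl]oxolan-2-one | CC[Si](CC)(CC)O[C@H]1CC(=O)O[C@@H]1CO[Si](CC)(CC)CC | intermediate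
4 | (2S,3S)-5-oxo-3-(triethylsilyloxy)oxolane-2-carbaldehyde | CC[Si](CC)(CC)O[C@H]1CC(=O)O[C@@H]1C=O | intermediate
5 | (4S,5R)-5-(2-methylprop-1-en-1-yl)-4-(triethylsilyloxy)oxolan-2-one | CC[Si](CC)(CC)O[C@H]1CC(=O)O[C@@H]1C=C(C)C | intermediate
6 | acetaldehyde | CC=O | starting material
7 | (3S,4S,5R)-3-(1-hydroxyethyl)-5-(2-methylprop-1-en-1-yl)-4-(triethylsilyloxy)oxolan-2-one, carbinol epimers | CC[Si](CC)(CC)O[C@H]1[C@H](C(C)O)C(=O)O[C@@H]1C=C(C)C | intermediate
8 | methanesulfonate of 7 | CC[Si](CC)(CC)O[C@H]1[C@H](C(C)OS(C)(=O)=O)C(=O)O[C@@H]1C=C(C)C | intermediate (not isolated)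
9 | (3E,4S,5R)-3-ethylidene-5-(2-methylprop-1-en-1-yl)-4-(triethylsilyloxy)oxolan-2-one | CC[Si](CC)(CC)O[C@H]1/C(=C\C)C(=O)O[C@@H]1C=C(C)C | intermediate
10 | tert-butyl{[(4S,5R)-3-ethenyl-5-(2-methylprop-1-en-1-yl)-4-(triethylsilyloxy)-4,5-dihydrofuran-2-yl]oxy}dimethylsilane | C=CC1=C(O[Si](C)(C)C(C)(C)C)O[C@H](C=C(C)C)[C@H]1O[Si](CC)(CC)CC | intermediate
11 | methyl (E)-4-hydroxycinnamate | COC(=O)/C=C/c1ccc(O)cc1 | starting material
12 | methyl (2E)-3-(4-{[tert-butyl(dimethyl)silyl]oxy}phenyl)prop-2-enoate | COC(=O)/C=C/c1ccc(O[Si](C)(C)C(C)(C)C)cc1 | intermediate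
13 | (2E)-3-(4-{[tert-butyl(dimethyl)silyl]oxy}phenyl)prop-2-en-1-ol | OC/C=C/c1ccc(O[Si](C)(C)C(C)(C)C)cc1 | intermediate
14 | {4-[(1E)-3-bromoprop-1-en-1-yl]phenoxy}(tert-butyl)dimethylsilane | BrC/C=C/c1ccc(O[Si](C)(C)C(C)(C)C)cc1 | intermediate
15 | nerol, (2Z)-3,7-dimethylocta-2,6-dien-1-ol | CC(C)=CCC/C(C)=C\CO | starting material
16 | tert-butyl(4-{(1E)-3-{[(2Z)-3,7-dimethylocta-2,6-dien-1-yl]oxy}prop-1-en-1-yl}phenoxy)dimethylsilane | CC(C)=CCC/C(C)=C\COC/C=C/c1ccc(O[Si](C)(C)C(C)(C)C)cc1 | intermediate
17 | (2E,6Z)-8-{[(2E)-3-(4-{[tert-butyl(dimethyl)silyl]oxy}phenyl)prop-2-en-1-yl]oxy}-2,6-dimethylocta-2,6-dien-1-ol | OC/C(C)=C/CC/C(C)=C\COC/C=C/c1ccc(O[Si](C)(C)C(C)(C)C)cc1 | intermediate (not isolated)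
18 | (2E,6Z)-8-{[(2E)-3-(4-{[tert-butyl(dimethyl)silyl]oxy}phenyl)prop-2-en-1-yl]oxy}-2,6-dimethylocta-2,6-dienal | O=C/C(C)=C/CC/C(C)=C\COC/C=C/c1ccc(O[Si](C)(C)C(C)(C)C)cc1 | intermediate
19 | aldol product: free C3′ (R) hydroxyl, C4 triethylsilyl ether, aryl tert-butyldimethylsilyl ether | CC[Si](CC)(CC)O[C@H]1/C(=C\C[C@@H](O)/C(C)=C/CC/C(C)=C\COC/C=C/c2ccc(O[Si](C)(C)C(C)(C)C)cc2)C(=O)O[C@@H]1C=C(C)C | intermediate
20 | 3′-O-tert-butyldimethylsilyl ether of 19 | CC[Si](CC)(CC)O[C@H]1/C(=C\C[C@@H](O[Si](C)(C)C(C)(C)C)/C(C)=C/CC/C(C)=C\COC/C=C/c2ccc(O[Si](C)(C)C(C)(C)C)cc2)C(=O)O[C@@H]1C=C(C)C | intermediate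
21 | 4-hydroxy lactone, C3′ and aryl tert-butyldimethylsilyl ethers | O[C@H]1/C(=C\C[C@@H](O[Si](C)(C)C(C)(C)C)/C(C)=C/CC/C(C)=C\COC/C=C/c2ccc(O[Si](C)(C)C(C)(C)C)cc2)C(=O)O[C@@H]1C=C(C)C | intermediate
22 | 4-acetoxy lactone, C3′ and aryl tert-butyldimethylsilyl ethers | CC(=O)O[C@H]1/C(=C\C[C@@H](O[Si](C)(C)C(C)(C)C)/C(C)=C/CC/C(C)=C\COC/C=C/c2ccc(O[Si](C)(C)C(C)(C)C)cc2)C(=O)O[C@@H]1C=C(C)C | intermediate
23 | CNP0237370.1, (2R,3S,4E)-4-[(3R,4E,8Z)-3-hydroxy-10-{[(2E)-3-(4-hydroxyphenyl)prop-2-en-1-yl]oxy}-4,8-dimethyldeca-4,8-dien-1-ylidene]-2-(2-methylprop-1-en-1-yl)-5-oxooxolan-3-yl acetate | CC(=O)O[C@H]1/C(=C\C[C@@H](O)/C(C)=C/CC/C(C)=C\COC/C=C/c2ccc(O)cc2)C(=O)O[C@@H]1C=C(C)C | target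

## Step count and least certain steps

Total: 17 steps. Longest linear sequence: 12 steps (steps 1–7 and 13–17, from 1). The side-chain branch (steps 8–12) has five steps before the union.

**Step 13 (key step).** Facial selectivity at C3′ may be incomplete, or the sense of induction may be opposite to that assumed. The dienolate may also ionise at C4 by loss of silanolate under Lewis acid, and turnover may be slow with an α-branched dienolate.
Fallback, from 10 and 18, returning at 19: an achiral BF3·OEt2-promoted vinylogous Mukaiyama aldol at −78 °C would give the C3′-epimeric aldol mixture F1. Dess–Martin periodinane buffered with NaHCO3 would oxidise it to the C3′ ketone F2, which is handled cold and neutral because its C2′ hydrogens are acidic. Corey–Bakshi–Shibata reduction with the (S)-2-methyl oxazaborolidine and catecholborane at −78 °C, with the α-branched alkenyl group as the large substituent, should return 19. C3′ is then set by reagent-controlled ketone reduction and not by the aldol.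

**Step 7.** The lithium dienolate may expel the C4 silanolate (β-elimination toward a vinyl furanone) before it is silylated, or silylation may occur at carbon.
Fallback, from 9, returning at 19: methanolysis with pyridinium p-toluenesulfonate would give the 4-hydroxy ethylidene lactone F3. Double deprotonation with 2.2 equiv LiN(i-Pr)2 makes the C4 oxygen an alkoxide, which is a very poor leaving group. Trapping both oxygens with Et3SiCl would give the bis(triethylsilyl) dienolate F4. This enters step 13 unchanged, because the ketene acetal silyl group is lost there, and gives 19.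

**Step 4.** The basic ylide may enolise the aldehyde, causing epimerisation at C5 or β-elimination of the C4 silyloxy group, or it may add to the lactone.
Fallback, from 4, returning at 5: Ramirez olefination (CBr4, PPh3, CH2Cl2, 0 °C, no base) would give the 1,1-dibromoalkene F5. Double Negishi methylation (MeZnCl, Pd(PPh3)4 as zerovalent palladium catalyst, THF) would then give 5.

**Step 12.** Allylic oxidation may compete at the C8′=C9′ alkene or at the ether methylenes, over-oxidation may occur, and conversion may be incomplete.
Fallback, from 16, returning at 18: epoxidation of the most electron-rich terminal alkene with mCPBA (NaHCO3, CH2Cl2, 0 °C) would give the terminal epoxide F6. Periodic acid cleavage would give the shortened aldehyde F7. Wittig reaction with the stabilised ylide 2-(triphenyl-λ5-phosphanylidene)propanal in warm toluene should give the (2E)-enal 18.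

**Step 11.** The alkoxide may take the silyl group from the aryl ether, and the labile bromide may ionise or react by SN2′.
Fallback, from 13, returning at 16: acetylation would give the cinnamyl acetate F8. Allylic etherification with the zinc alkoxide of 15 (Et2Zn, 0.5 equiv) and a zerovalent palladium catalyst formed from Pd(OAc)2 and 2-(di-tert-butylphosphino)biphenyl in THF should give the linear E ether 16. This avoids both the sodium alkoxide and the bromide 14.

## Further compounds

F1 | step 13 | C3′-epimeric mixture of 19 | CC[Si](CC)(CC)O[C@H]1/C(=C\CC(O)/C(C)=C/CC/C(C)=C\COC/C=C/c2ccc(O[Si](C)(C)C(C)(C)C)cc2)C(=O)O[C@@H]1C=C(C)C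
F2 | step 13 | C3′ ketone corresponding to 19 | CC[Si](CC)(CC)O[C@H]1/C(=C\CC(=O)/C(C)=C/CC/C(C)=C\COC/C=C/c2ccc(O[Si](C)(C)C(C)(C)C)cc2)C(=O)O[C@@H]1C=C(C)C
F3 | step 7 | (3E,4S,5R)-3-ethylidene-4-hydroxy-5-(2-methylprop-1-en-1-yl)oxolan-2-one | O[C@H]1/C(=C\C)C(=O)O[C@@H]1C=C(C)C
F4 | step 7 | {[(4S,5R)-3-ethenyl-5-(2-methylprop-1-en-1-yl)-4-(triethylsilyloxy)-4,5-dihydrofuran-2-yl]oxy}triethylsilane | C=CC1=C(O[Si](CC)(CC)CC)O[C@H](C=C(C)C)[C@H]1O[Si](CC)(CC)CC
F5 | step 4 | (4S,5R)-5-(2,2-dibromoethenyl)-4-(triethylsilyloxy)oxolan-2-one | CC[Si](CC)(CC)O[C@H]1CC(=O)O[C@@H]1C=C(Br)Br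
F6 | step 12 | tert-butyl(4-{(1E)-3-{[(2Z)-5-(3,3-dimethyloxiran-2-yl)-3-methylpent-2-en-1-yl]oxy}prop-1-en-1-yl}phenoxy)dimethylsilane, racemic at the epoxide | CC1(C)OC1CC/C(C)=C\COC/C=C/c2ccc(O[Si](C)(C)C(C)(C)C)cc2
F7 | step 12 | (4Z)-6-{[(2E)-3-(4-{[tert-butyl(dimethyl)silyl]oxy}phenyl)prop-2-en-1-yl]oxy}-4-methylhex-4-enal | O=CCC/C(C)=C\COC/C=C/c1ccc(O[Si](C)(C)C(C)(C)C)cc1
F8 | step 11 | (2E)-3-(4-{[tert-butyl(dimethyl)silyl]oxy}phenyl)prop-2-en-1-yl acetate | CC(=O)OC/C=C/c1ccc(O[Si](C)(C)C(C)(C)C)cc1
A1 | alternative 1 | 1,3-dioxoisoindolin-2-yl (2R,3S)-5-oxo-3-(triethylsilyloxy)oxolane-2-carboxylate | CC[Si](CC)(CC)O[C@H]1CC(=O)O[C@H]1C(=O)ON3C(=O)c2ccccc2C3=O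
A2 | alternative 1 | 1-bromo-2-methylprop-1-ene | CC(C)=CBr
A3 | alternative 1 | (4S,5R)-5-(2-methylprop-1-en-1-yl)-4-(triethylsilyloxy)oxolan-2-one | CC[Si](CC)(CC)O[C@H]1CC(=O)O[C@@H]1C=C(C)C
A4 | alternative 2 | acyclic alkenyl iodide diol, iodine on C3 trans to C2′, C4 and C5 as in the target | O[C@@H](/C(I)=C\C[C@@H](O[Si](C)(C)C(C)(C)C)/C(C)=C/CC/C(C)=C\COC/C=C/c1ccc(O[Si](C)(C)C(C)(C)C)cc1)[C@H](O)C=C(C)C
A5 | alternative 2 | carbon monoxide | [C-]#[O+]
A6 | alternative 2 | 4-hydroxy alkylidene lactone, bis-silyl ether | O[C@H]1/C(=C\C[C@@H](O[Si](C)(C)C(C)(C)C)/C(C)=C/CC/C(C)=C\COC/C=C/c2ccc(O[Si](C)(C)C(C)(C)C)cc2)C(=O)O[C@@H]1C=C(C)C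
A7 | alternative 3 | acyclic hydroxy acid with tertiary allylic alcohol, C4 triethylsilyl ether and two tert-butyldimethylsilyl ethers | OC(=O)/C(=C/C[C@@H](O[Si](C)(C)C(C)(C)C)/C(C)=C/CC/C(C)=C\COC/C=C/c1ccc(O[Si](C)(C)C(C)(C)C)cc1)[C@H](O[Si](CC)(CC)CC)/C=C/C(C)(C)O
A8 | alternative 3 | trans lactone with C4 triethylsilyl ether and two tert-butyldimethylsilyl ethers | CC[Si](CC)(CC)O[C@H]1/C(=C\C[C@@H](O[Si](C)(C)C(C)(C)C)/C(C)=C/CC/C(C)=C\COC/C=C/c2ccc(O[Si](C)(C)C(C)(C)C)cc2)C(=O)O[C@@H]1C=C(C)C
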